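**Retrosynthetic overview**
1. Target 26 comes from its 2'-O-allyl ether 25 by Pd(0) deallylation; 25 comes from p-quinol 23 by forming O1–C8a (oxa-Michael) and rearomatising ring A with loss of water.
2. Feature used: in ring A, O1 sits on C8a, ortho to C4a (which carries the C4 methylene) and meta to the C7 hydroxyl. C8a is therefore the enone β-carbon of the 4-alkyl-4-hydroxycyclohexa-2,5-dienone made from a plain para-alkylphenol, whose OH becomes the 7-OH.
3. 23 comes from phenol 21 by PhI(OAc)2/H2O with the primary alcohol held as a TBS ether, then HF·pyridine (no alkoxide is generated). 21 comes from Evans benzylation of imide 12 with bromide 16, which forms C3–C4 and sets C3.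
4. 12 comes from 2,4-dihydroxybenzaldehyde by C3'-prenylation, pyran annulation with prenal, O-allylation, van Leusen one-carbon homologation, hydrolysis and N-acylation.
5. Ring order: the 2,2-dimethylpyran on ring B (step 2), the dearomatised ring A (step 14), then ring C together with the re-formed aromatic ring A (step 16).

Key step: step 16

Abbreviations: Ar = 7-(allyloxy)-2,2-dimethyl-8-(3-methylbut-2-en-1-yl)-2H-chromen-6-yl (ring B with its fused pyran, 2'-oxygen allylated); TBS = tert-butyldimethylsilyl.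
Remark on configuration: C3 is R in the target because the oxygen-bearing C2 arm outranks the aryl group. The same spatial arrangement is R in every intermediate from 18 onward and requires the (R)-configured auxiliary.

**Route**

Step 1
Reactants: 1 2,4-dihydroxybenzaldehyde; 2 prenyl bromide (1-bromo-3-methylbut-2-ene)
Product: 3 2,4-dihydroxy-3-(3-methylbut-2-en-1-yl)benzaldehyde
Conditions: KOH (2 equiv), H2O, 0 °C to rt
Reagents that add atoms: none
Why: Phenolate C-alkylation in water, where hydrogen bonding to oxygen suppresses O-alkylation, should favour C3, the carbon flanked by both oxygens, and the 3-prenyl isomer is separated from the C5 and O-alkylated isomers.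

Step 2
Reactants: 3 2,4-dihydroxy-3-(3-methylbut-2-en-1-yl)benzaldehyde; 4 3-methylbut-2-enal
Product: 5 7-hydroxy-2,2-dimethyl-8-(3-methylbut-2-en-1-yl)-2H-chromene-6-carbaldehyde
Conditions: ethylenediammonium diacetate (10 mol %), xylene, 140 °C
Reagents that add atoms: none
Why: Knoevenagel-type condensation of the enal at C5, the only free carbon ortho to the 4-hydroxyl, gives an ortho-quinone methide that closes by oxa-6π electrocyclisation to the linear 2,2-dimethyl-2H-chromene, while the chelated 2-hydroxyl has no free ortho carbon.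

Step 3
Reactants: 5 7-hydroxy-2,2-dimethyl-8-(3-methylbut-2-en-1-yl)-2H-chromene-6-carbaldehyde
Product: 6 7-(allyloxy)-2,2-dimethyl-8-(3-methylbut-2-en-1-yl)-2H-chromene-6-carbaldehyde (ArCHO)
Conditions: allyl bromide (1.5 equiv), K2CO3, DMF, 50 °C
Reagents that add atoms: allyl bromide, C=CCBr
Why: Williamson etherification of the remaining chelated phenol installs a group that survives base, hydride, fluoride, iodine(III) and mild acid and is removable at the end under neutral Pd(0) conditions.

Step 4
Reactants: 6 ArCHO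
Product: 8 arylacetonitrile ArCH2CN, via N-(2-Ar-1-tosylvinyl)formamide 7 (not isolated)
Conditions: TosMIC (1.3 equiv), t-BuOK (2.6 equiv), DME, −40 °C; then MeOH, reflux
Reagents that add atoms: TosMIC (p-toluenesulfonylmethyl isocyanide), [C-]#[N+]CS(=O)(=O)c1ccc(C)cc1
Why: van Leusen reductive cyanation, in which the TosMIC anion adds to the aldehyde, the oxazoline opens to the N-(1-tosylvinyl)formamide anion and methanolysis expels formate and sulfinate, gives the one-carbon-homologated nitrile under purely basic conditions that the chromene, prenyl and allyl ether tolerate.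

Step 5
Reactants: 8 arylacetonitrile ArCH2CN
Product: 9 arylacetic acid ArCH2CO2H
Conditions: KOH (excess), EtOH/H2O, reflux; then cold 1 M HCl to pH 3
Reagents that add atoms: potassium hydroxide, [K+].[OH-]; water, O
Why: Alkaline nitrile hydrolysis touches none of the base-stable ether and alkene groups, and the acid is liberated by brief cold acidification.

Step 6
Reactants: 9 arylacetic acid ArCH2CO2H; 10 (R)-4-benzyloxazolidin-2-one
Product: 12 (R)-4-benzyl-3-(2-Ar-acetyl)oxazolidin-2-one, via mixed pivalic anhydride 11 (not isolated)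
Conditions: PivCl, Et3N, THF, −20 to 0 °C; then LiCl, 10, rt
Reagents that add atoms: none
Why: Mixed-anhydride N-acylation of the oxazolidinone under LiCl/Et3N activation takes place at the less hindered arylacetyl carbonyl and needs no strong base.

Step 7
Reactants: 13 4-hydroxybenzaldehyde
Product: 14 4-(tert-butyldimethylsilyloxy)benzaldehyde
Conditions: TBSCl, imidazole, DMF, rt
Reagents that add atoms: tert-butyldimethylsilyl chloride, CC(C)(C)[Si](C)(C)Cl
Why: Standard imidazole-promoted silylation of the only hydroxyl.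

Step 8
Reactants: 14 4-(tert-butyldimethylsilyloxy)benzaldehyde
Product: 15 [4-(tert-butyldimethylsilyloxy)phenyl]methanol
Conditions: NaBH4, MeOH, 0 °C
Reagents that add atoms: none
Why: Borohydride reduction of an aryl aldehyde leaves the aryl silyl ether intact at 0 °C.

Step 9
Reactants: 15 [4-(tert-butyldimethylsilyloxy)phenyl]methanol
Product: 16 4-(tert-butyldimethylsilyloxy)benzyl bromide
Conditions: CBr4, PPh3, CH2Cl2, 0 °C; used promptly
Reagents that add atoms: carbon tetrabromide, BrC(Br)(Br)Br
Why: Appel bromination converts the benzylic alcohol to the bromide under neutral conditions that keep the silyl ether.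

Step 10
Reactants: 12 (R)-4-benzyl-3-(2-Ar-acetyl)oxazolidin-2-one; 16 4-(tert-butyldimethylsilyloxy)benzyl bromide
Product: 18 (R)-4-benzyl-3-[(2R)-2-Ar-3-(4-TBSO-phenyl)propanoyl]oxazolidin-2-one, via sodium (Z)-enolate 17 (not isolated)
Conditions: NaHMDS (1.1 equiv), THF, −78 °C; then 16, −78 to −40 °C; AcOH quench
Reagents that add atoms: none
Why: Evans asymmetric alkylation, in which the chelated sodium (Z)-enolate is attacked by the benzylic bromide on the face opposite the auxiliary's C4 benzyl group, forms C3–C4 and with the (R)-auxiliary sets the α-carbon (future C3) as R.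

Step 11
Reactants: 18 (R)-4-benzyl-3-[(2R)-2-Ar-3-(4-TBSO-phenyl)propanoyl]oxazolidin-2-one
Product: 19 (2R)-2-Ar-3-[4-(tert-butyldimethylsilyloxy)phenyl]propan-1-ol
Conditions: LiBH4, MeOH (1 equiv), THF, 0 °C
Reagents that add atoms: none
Why: Reductive cleavage of the imide by lithium borohydride at the exocyclic carbonyl gives the primary alcohol at low temperature without enolising the α-aryl centre, and the auxiliary is recovered.

Step 12
Reactants: 19 (2R)-2-Ar-3-[4-(tert-butyldimethylsilyloxy)phenyl]propan-1-ol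
Product: 20 bis-TBS ether tert-butyl{4-[(2R)-2-Ar-3-(tert-butyldimethylsilyloxy)propyl]phenoxy}dimethylsilane
Conditions: TBSCl, imidazole, DMF, rt
Reagents that add atoms: tert-butyldimethylsilyl chloride, CC(C)(C)[Si](C)(C)Cl
Why: Silylation masks the primary alcohol that would otherwise attack the ipso carbon during the phenol oxidation.

Step 13
Reactants: 20 bis-TBS ether
Product: 21 4-[(2R)-2-Ar-3-(tert-butyldimethylsilyloxy)propyl]phenol
Conditions: KHF2 (2.5 equiv), MeOH, rt
Reagents that add atoms: none
Why: Bifluoride cleaves aryl silyl ethers selectively because phenoxide is a far better leaving group from silicon than a primary alkoxide, so the alkyl TBS ether should remain.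

Step 14
Reactants: 21 4-[(2R)-2-Ar-3-(tert-butyldimethylsilyloxy)propyl]phenol
Product: 22 4-hydroxy-4-[(2R)-2-Ar-3-(tert-butyldimethylsilyloxy)propyl]cyclohexa-2,5-dien-1-one
Conditions: PhI(OAc)2 (1.1 equiv), MeCN/H2O (3:1), 0 °C
Reagents that add atoms: water, O
Why: Iodine(III) oxidative dearomatisation, with ligand exchange at the phenol oxygen and para attack of water on the activated ring, gives the p-quinol, since a free phenol is oxidised much faster than aryl ethers or unactivated alkenes and the silylated side-chain oxygen cannot compete with water for the ipso carbon.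

Step 15
Reactants: 22 4-hydroxy-4-[(2R)-2-Ar-3-(tert-butyldimethylsilyloxy)propyl]cyclohexa-2,5-dien-1-one
Product: 23 4-hydroxy-4-[(2R)-2-Ar-3-hydroxypropyl]cyclohexa-2,5-dien-1-one
Conditions: HF·pyridine, pyridine, THF, 0 °C to rt; used without delay
Reagents that add atoms: none
Why: Buffered fluoride desilylation frees the primary alcohol without ever generating an alkoxide, so the hydroxy quinol should be isolable before conjugate addition sets in.

Step 16
Reactants: 23 4-hydroxy-4-[(2R)-2-Ar-3-hydroxypropyl]cyclohexa-2,5-dien-1-one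
Product: 25 (3R)-3-Ar-3,4-dihydro-2H-chromen-7-ol (2'-O-allyl ether of the target), via cis-fused hydroxy enone 24 (not isolated)
Conditions: TsOH·H2O (0.2 equiv), toluene (0.01 M), rt then 50 °C
Reagents that add atoms: none
Why: Acid activates the cross-conjugated dienone and the primary hydroxyl adds to an enone β-carbon in a 6-exo-trig oxa-Michael closure that forms O1–C8a and the dihydropyran ring, giving cis-fused hydroxy enone 24. Acid-catalysed enolisation, ionisation of the tertiary allylic 4a-hydroxyl to an oxygen-stabilised arenium-type cation and loss of the 8a proton then aromatise the carbocycle, the former carbonyl oxygen emerging as the 7-OH para to C4a and meta to O1. The closest known reaction types are the intramolecular oxa-Michael addition of quinol-tethered alcohols and the conjugate addition/dehydrative aromatisation of p-quinols to meta-substituted phenols. No stereocentre is created in the product, because the two ring-fusion centres of 24 are erased on aromatisation and C3, which is not α to any carbonyl, is untouched. The two enone arms are diastereotopic but converge on the same arene, so only chemoselectivity is needed: the 2'-O-allyl group keeps the B-ring oxygen from adding to the dienone or closing onto the prenyl group, the only free B-ring carbon (C6') is meta to both ether oxygens and so a poor Friedel–Crafts donor, and catalytic acid at high dilution disfavours bimolecular reactions of the chromene.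

Step 17
Reactants: 25 (3R)-3-Ar-3,4-dihydro-2H-chromen-7-ol
Product: 26 (3R)-3-[7-hydroxy-2,2-dimethyl-8-(3-methylbut-2-en-1-yl)-2H-chromen-6-yl]-3,4-dihydro-2H-chromen-7-ol (target)
Conditions: Pd(PPh3)4 (5 mol %), morpholine (10 equiv), THF, rt, degassed
Reagents that add atoms: none
Why: Tsuji–Trost deallylation, in which Pd(0) ionises the aryl allyl ether to a π-allyl complex that morpholine traps, frees the 2'-phenol under neutral conditions that leave the prenyl group, the chromene and C3 untouched.

**Compound list**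
1 | 2,4-dihydroxybenzaldehyde | O=Cc1ccc(O)cc1O | starting material
2 | prenyl bromide (1-bromo-3-methylbut-2-ene) | CC(C)=CCBr | starting material
3 | 2,4-dihydroxy-3-(3-methylbut-2-en-1-yl)benzaldehyde | O=Cc1ccc(O)c(CC=C(C)C)c1O | intermediate
4 | 3-methylbut-2-enal | CC(C)=CC=O | starting material
5 | 7-hydroxy-2,2-dimethyl-8-(3-methylbut-2-en-1-yl)-2H-chromene-6-carbaldehyde | O=Cc1cc2C=CC(C)(C)Oc2c(CC=C(C)C)c1O | intermediate
6 | 7-(allyloxy)-2,2-dimethyl-8-(3-methylbut-2-en-1-yl)-2H-chromene-6-carbaldehyde (ArCHO) | C=CCOc1c(C=O)cc2C=CC(C)(C)Oc2c1CC=C(C)C | intermediate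
7 | N-(2-Ar-1-tosylvinyl)formamide (present as its potassium salt, not isolated) | C=CCOc1c(C=C(NC=O)S(=O)(=O)c3ccc(C)cc3)cc2C=CC(C)(C)Oc2c1CC=C(C)C | intermediate
8 | 2-Ar-acetonitrile (ArCH2CN) | C=CCOc1c(CC#N)cc2C=CC(C)(C)Oc2c1CC=C(C)C | intermediate
9 | 2-Ar-acetic acid (ArCH2CO2H) | C=CCOc1c(CC(=O)O)cc2C=CC(C)(C)Oc2c1CC=C(C)C | intermediate
10 | (R)-4-benzyloxazolidin-2-one | O=C1N[C@H](Cc2ccccc2)CO1 | starting material
11 | 2-Ar-acetic pivalic anhydride (not isolated) | C=CCOc1c(CC(=O)OC(=O)C(C)(C)C)cc2C=CC(C)(C)Oc2c1CC=C(C)C | intermediate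
12 | (R)-4-benzyl-3-(2-Ar-acetyl)oxazolidin-2-one | C=CCOc1c(CC(=O)N3[C@H](Cc4ccccc4)COC3=O)cc2C=CC(C)(C)Oc2c1CC=C(C)C | intermediate
13 | 4-hydroxybenzaldehyde | O=Cc1ccc(O)cc1 | starting material
14 | 4-(tert-butyldimethylsilyloxy)benzaldehyde | O=Cc1ccc(O[Si](C)(C)C(C)(C)C)cc1 | intermediate
15 | [4-(tert-butyldimethylsilyloxy)phenyl]methanol | OCc1ccc(O[Si](C)(C)C(C)(C)C)cc1 | intermediate
16 | 4-(tert-butyldimethylsilyloxy)benzyl bromide | BrCc1ccc(O[Si](C)(C)C(C)(C)C)cc1 | intermediate
17 | sodium (Z)-enolate of 12 (not isolated) | C=CCOc1c(/C=C(\[O-])N3[C@H](Cc4ccccc4)COC3=O)cc2C=CC(C)(C)Oc2c1CC=C(C)C.[Na+] | intermediate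
18 | (R)-4-benzyl-3-[(2R)-2-Ar-3-(4-TBSO-phenyl)propanoyl]oxazolidin-2-one | C=CCOc1c([C@@H](Cc3ccc(O[Si](C)(C)C(C)(C)C)cc3)C(=O)N3[C@H](Cc4ccccc4)COC3=O)cc2C=CC(C)(C)Oc2c1CC=C(C)C | intermediate
19 | (2R)-2-Ar-3-[4-(tert-butyldimethylsilyloxy)phenyl]propan-1-ol | C=CCOc1c([C@@H](Cc3ccc(O[Si](C)(C)C(C)(C)C)cc3)CO)cc2C=CC(C)(C)Oc2c1CC=C(C)C | intermediate
20 | tert-butyl{4-[(2R)-2-Ar-3-(tert-butyldimethylsilyloxy)propyl]phenoxy}dimethylsilane (bis-TBS ether) | C=CCOc1c([C@@H](Cc3ccc(O[Si](C)(C)C(C)(C)C)cc3)CO[Si](C)(C)C(C)(C)C)cc2C=CC(C)(C)Oc2c1CC=C(C)C | intermediate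
21 | 4-[(2R)-2-Ar-3-(tert-butyldimethylsilyloxy)propyl]phenol | C=CCOc1c([C@@H](Cc3ccc(O)cc3)CO[Si](C)(C)C(C)(C)C)cc2C=CC(C)(C)Oc2c1CC=C(C)C | intermediate
22 | 4-hydroxy-4-[(2R)-2-Ar-3-(tert-butyldimethylsilyloxy)propyl]cyclohexa-2,5-dien-1-one | C=CCOc1c([C@@H](CC3(O)C=CC(=O)C=C3)CO[Si](C)(C)C(C)(C)C)cc2C=CC(C)(C)Oc2c1CC=C(C)C | intermediate
23 | 4-hydroxy-4-[(2R)-2-Ar-3-hydroxypropyl]cyclohexa-2,5-dien-1-one (key-step precursor) | C=CCOc1c([C@@H](CC3(O)C=CC(=O)C=C3)CO)cc2C=CC(C)(C)Oc2c1CC=C(C)C | intermediate
24 | (3R)-3-Ar-4a-hydroxy-2,3,4,4a,8,8a-hexahydro-7H-chromen-7-one (cis ring fusion, both ring-fusion diastereomers, not isolated) | C=CCOc1c([C@@H]3COC4CC(=O)C=CC4(O)C3)cc2C=CC(C)(C)Oc2c1CC=C(C)C | intermediate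
25 | (3R)-3-Ar-3,4-dihydro-2H-chromen-7-ol (2'-O-allyl ether of the target) | C=CCOc1c([C@@H]3COc4cc(O)ccc4C3)cc2C=CC(C)(C)Oc2c1CC=C(C)C | intermediate
26 | (3R)-3-[7-hydroxy-2,2-dimethyl-8-(3-methylbut-2-en-1-yl)-2H-chromen-6-yl]-3,4-dihydro-2H-chromen-7-ol | CC(C)=CCc1c(O)c([C@@H]2COc3cc(O)ccc3C2)cc2c1OC(C)(C)C=C2 | target

**Step count**
Total: 17 steps. Longest linear sequence: 14 steps (steps 1–6, then 10–17); the A-ring branch (steps 7–9) joins at step 10.

**Steps most likely to fail**

Step 16 (key step). The dehydrative aromatisation may lag behind acid-induced side reactions of ring B (protonation of the electron-rich chromene or the prenyl alkene, then oligomerisation or ether formation), or the sequence may stall after the conjugate addition. The fallback sets out from imide 12 and comes back at 25; it buys the A-ring oxygen pattern and closes ring C by Mitsunobu etherification, so no acid touches ring B. Compound 1 would be bis-silylated to 2,4-bis(tert-butyldimethylsilyloxy)benzaldehyde F1, reduced with NaBH4 to [2,4-bis(tert-butyldimethylsilyloxy)phenyl]methanol F2 and brominated (CBr4, PPh3) to 2,4-bis(tert-butyldimethylsilyloxy)benzyl bromide F3. Enolate 17 would be alkylated with F3 under the conditions of step 10 to give the (2R)-alkylated imide F4, LiBH4 would give the primary alcohol F5, and TBAF/AcOH would remove both aryl silyl ethers to give the resorcinol triol F6. PPh3/DIAD in THF at 0 °C under high dilution would then join the ortho phenol to the primary carbon (no stereocentre involved) and give 25.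

Step 14. The oxidant may fail to discriminate: oxidation of the electron-rich chromene ring, or capture of the activated phenol by something other than water, would erode the para-hydroxylation. The fallback sets out from acid 9 and comes back at 22; it builds the quinol by carbanion addition to a quinone monoketal, so no oxidant meets ring B. Acid 9 would be attached (as in step 6) to (S)-4-benzyloxazolidin-2-one to give the (S)-imide F7. Its titanium enolate (TiCl4, i-Pr2NEt, CH2Cl2, 0 °C) would be hydroxymethylated with 1,3,5-trioxane/TiCl4 to give the (2R)-hydroxymethyl imide F8; here the new arm is the future C2, which is why the enantiomeric auxiliary is needed. Silylation would give the TBS ether F9, LiBH4 the mono-protected diol F10, and I2/PPh3/imidazole the primary iodide F11. Iodine–lithium exchange (t-BuLi, Et2O, −78 °C) and 1,2-addition to 4,4-dimethoxycyclohexa-2,5-dien-1-one would give the quinol dimethyl ketal F12, which dilute aqueous acetic acid would hydrolyse to 22.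

Step 1. Regiocontrol of the phenolate alkylation may be poor (attack at C5 or on oxygen, and double alkylation). The fallback sets out from 1 and comes back at 3. Pd(PPh3)4-catalysed O-alkylation of the free, non-chelated 4-hydroxyl with tert-butyl 2-methylbut-3-en-2-yl carbonate would give the 1,1-dimethylallyl ether 2-hydroxy-4-[(2-methylbut-3-en-2-yl)oxy]benzaldehyde F13. Aromatic Claisen rearrangement (N,N-diethylaniline, about 120 °C) would then deliver the prenyl group with allylic inversion to C3, the ortho position favoured by bond fixation in the chelated salicylaldehyde, giving 3.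

**Further compounds**
F1 | step 16 | 2,4-bis(tert-butyldimethylsilyloxy)benzaldehyde | O=Cc1ccc(O[Si](C)(C)C(C)(C)C)cc1O[Si](C)(C)C(C)(C)C
F2 | step 16 | [2,4-bis(tert-butyldimethylsilyloxy)phenyl]methanol | OCc1ccc(O[Si](C)(C)C(C)(C)C)cc1O[Si](C)(C)C(C)(C)C
F3 | step 16 | 2,4-bis(tert-butyldimethylsilyloxy)benzyl bromide | BrCc1ccc(O[Si](C)(C)C(C)(C)C)cc1O[Si](C)(C)C(C)(C)C
F4 | step 16 | (R)-4-benzyl-3-{(2R)-2-Ar-3-[2,4-bis(tert-butyldimethylsilyloxy)phenyl]propanoyl}oxazolidin-2-one | C=CCOc1c([C@@H](Cc3ccc(O[Si](C)(C)C(C)(C)C)cc3O[Si](C)(C)C(C)(C)C)C(=O)N3[C@H](Cc4ccccc4)COC3=O)cc2C=CC(C)(C)Oc2c1CC=C(C)C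
F5 | step 16 | (2R)-2-Ar-3-[2,4-bis(tert-butyldimethylsilyloxy)phenyl]propan-1-ol | C=CCOc1c([C@@H](Cc3ccc(O[Si](C)(C)C(C)(C)C)cc3O[Si](C)(C)C(C)(C)C)CO)cc2C=CC(C)(C)Oc2c1CC=C(C)C
F6 | step 16 | 4-[(2R)-2-Ar-3-hydroxypropyl]benzene-1,3-diol | C=CCOc1c([C@@H](Cc3ccc(O)cc3O)CO)cc2C=CC(C)(C)Oc2c1CC=C(C)C
F7 | step 14 | (S)-4-benzyl-3-(2-Ar-acetyl)oxazolidin-2-one | C=CCOc1c(CC(=O)N3[C@@H](Cc4ccccc4)COC3=O)cc2C=CC(C)(C)Oc2c1CC=C(C)C
F8 | step 14 | (S)-4-benzyl-3-[(2R)-2-Ar-3-hydroxypropanoyl]oxazolidin-2-one | C=CCOc1c([C@@H](C(=O)N3[C@@H](Cc4ccccc4)COC3=O)CO)cc2C=CC(C)(C)Oc2c1CC=C(C)C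
F9 | step 14 | (S)-4-benzyl-3-[(2R)-2-Ar-3-(tert-butyldimethylsilyloxy)propanoyl]oxazolidin-2-one | C=CCOc1c([C@@H](C(=O)N3[C@@H](Cc4ccccc4)COC3=O)CO[Si](C)(C)C(C)(C)C)cc2C=CC(C)(C)Oc2c1CC=C(C)C
F10 | step 14 | (2S)-2-Ar-3-(tert-butyldimethylsilyloxy)propan-1-ol | C=CCOc1c([C@@H](CO)CO[Si](C)(C)C(C)(C)C)cc2C=CC(C)(C)Oc2c1CC=C(C)C
F11 | step 14 | tert-butyl{[(2R)-2-Ar-3-iodopropyl]oxy}dimethylsilane | C=CCOc1c([C@@H](CI)CO[Si](C)(C)C(C)(C)C)cc2C=CC(C)(C)Oc2c1CC=C(C)C
F12 | step 14 | 1-[(2R)-2-Ar-3-(tert-butyldimethylsilyloxy)propyl]-4,4-dimethoxycyclohexa-2,5-dien-1-ol | C=CCOc1c([C@@H](CC3(O)C=CC(OC)(OC)C=C3)CO[Si](C)(C)C(C)(C)C)cc2C=CC(C)(C)Oc2c1CC=C(C)C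
F13 | step 1 | 2-hydroxy-4-[(2-methylbut-3-en-2-yl)oxy]benzaldehyde | O=Cc1ccc(OC(C)(C)C=C)cc1O
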